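Isochromene numbering: ring A is the carbocycle C4a–C8a, ring B the pyran O2/C1/C3/C4. The plan rests on cutting the enol-ether bond O2–C3. C3 is the δ-carbon of the push–pull dienone O2–C3=C4–C4a=C8a–C8=O, and its own side chain ends in a carboxyl group that can reach it. The precursor therefore holds C3 as an (E)-γ-ylidene-γ-butyrolactone on C4a, beside a silylated hydroxymethyl group on C8a. One fluoride treatment frees the C1 alcohol and both phenols. The alcohol adds to C3 and expels the lactone carboxylate, which closes ring B and releases the propanoic acid. Ring A, with C6 and C7, comes from (R)-carvone.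

Key step: step 9

Remark on the chemistry: 11 is a tautomer mixture and is drawn as its C4a enol. In 9, 10 and 16 one center is left undefined because both epimers lead on and the center is erased later.

Step 1
Reactants: 1 (R)-(−)-carvone
Product: 2 (5R,6R)-2-methyl-5-(prop-1-en-2-yl)-6-{[(triisopropylsilyl)oxy]methyl}cyclohex-2-en-1-one
Conditions: LiN(i-Pr)2 (LDA), THF, −78 °C; TOM-Cl, n-Bu4NI (cat.), −78 → −20 °C
Reagents that add atoms: (triisopropylsiloxy)methyl chloride (TOM-Cl), ClCO[Si](C(C)C)(C(C)C)C(C)C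
Why: Alkylation of the kinetic cross-conjugated lithium enolate with an α-chloro ether (as practised with BOM-Cl and SEM-Cl) brings in C1 with its oxygen already protected and occurs anti to the isopropenyl group, setting a temporary center that step 6 erases.

Step 2
Reactants: 2 silyloxymethyl carvone
Product: 3 (1R,3R,4R,6R)-1-methyl-4-(prop-1-en-2-yl)-3-{[(triisopropylsilyl)oxy]methyl}-7-oxabicyclo[4.1.0]heptan-2-one
Conditions: 30% H2O2, NaOH (cat.), MeOH, 0 °C
Reagents that add atoms: hydrogen peroxide, OO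
Why: Weitz–Scheffer nucleophilic epoxidation touches only the enone, and hydroperoxide adds to the face anti to the isopropenyl group, which sets the C–O center that becomes (6R).

Step 3
Reactants: 3 epoxy ketone
Product: 4 (2R,3R,5R,6R)-3-hydroxy-2-methyl-5-(prop-1-en-2-yl)-6-{[(triisopropylsilyl)oxy]methyl}cyclohexan-1-one
Conditions: SmI2 (2.2 equiv), THF–MeOH, −90 °C
Reagents that add atoms: none
Why: Single-electron reductive opening of the α,β-epoxy ketone cleaves the α C–O bond, and axial protonation of the trivalent samarium enolate places the methyl group equatorial and cis to the axial hydroxyl, which is also the thermodynamic epimer and sets (7R).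

Step 4
Reactants: 5 orsellinic acid (2,4-dihydroxy-6-methylbenzoic acid)
Product: 6 tert-butyldimethylsilyl 2,4-bis[(tert-butyldimethylsilyl)oxy]-6-methylbenzoate
Conditions: TBSCl (3.5 equiv), imidazole, DMAP (cat.), DMF, 40 °C
Reagents that add atoms: tert-butyldimethylsilyl chloride, CC(C)(C)[Si](C)(C)Cl
Why: Exhaustive silylation masks both phenols for the ozone, triflation and palladium steps and gives a silyl ester that can be turned into the acid chloride under neutral conditions.

Step 5
Reactants: 4 hydroxy ketone; 6 tris-silylated orsellinic acid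
Product: 8 (1R,2R,4R,5R)-2-methyl-3-oxo-5-(prop-1-en-2-yl)-4-{[(triisopropylsilyl)oxy]methyl}cyclohexyl 2,4-bis[(tert-butyldimethylsilyl)oxy]-6-methylbenzoate, via acid chloride 7 (not isolated)
Conditions: 6, (COCl)2, DMF (cat.), CH2Cl2, 0 °C → rt; then 4, pyridine, DMAP, CH2Cl2, 0 °C → rt
Reagents that add atoms: none
Why: The chloroiminium salt converts the silyl ester into the acid chloride without free acid, and DMAP-catalysed acylation of the C6 hydroxyl keeps the configuration because the C–O bond is not touched.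

Step 6
Reactants: 8 isopropenyl keto ester
Product: 11 (1R,2R)-5-hydroxy-2-methyl-3-oxo-4-{[(triisopropylsilyl)oxy]methyl}cyclohex-4-en-1-yl 2,4-bis[(tert-butyldimethylsilyl)oxy]-6-methylbenzoate (enol form of the 1,3-dione), via methoxy hydroperoxide 9 (not isolated), via TEMPO alkoxyamine 10 (not isolated)
Conditions: O3, MeOH–CH2Cl2, −78 °C; FeSO4·7H2O, TEMPO, −78 °C → rt; then mCPBA (1.1 equiv), CH2Cl2, 0 °C; product used at once
Reagents that add atoms: TEMPO (its oxygen becomes the C4a oxygen), CC1(C)CCCC(C)(C)N1[O]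
Why: Dealkenylative oxidation swaps the isopropenyl group, whose stereocontrol task is done, for the C4a oxygen and erases the temporary centers C4a and C8a by enolization; the sequence is ozonolysis in methanol, O–O cleavage by divalent iron, β-scission with loss of methyl acetate, capture of the C4a radical by TEMPO and peracid fragmentation of the secondary alkoxyamine.

Step 7
Reactants: 11 1,3-dione
Product: 12 (1R,2R)-2-methyl-3-oxo-4-{[(triisopropylsilyl)oxy]methyl}-5-[(trifluoromethanesulfonyl)oxy]cyclohex-4-en-1-yl 2,4-bis[(tert-butyldimethylsilyl)oxy]-6-methylbenzoate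
Conditions: Tf2O, 2,6-lutidine, CH2Cl2, −78 °C
Reagents that add atoms: trifluoromethanesulfonic anhydride, O=S(=O)(OS(=O)(=O)C(F)(F)F)C(F)(F)F
Why: O-sulfonylation of the dione enolate (vinylogous acyl triflate formation) should occur at the less hindered oxygen on C4a, flanked by the C5 methylene group, and not at the C8 oxygen next to the methyl-bearing C7.

Step 8
Reactants: 12 vinyl triflate; 13 pent-4-ynoic acid
Product: 14 (1R,2R)-2-methyl-3-oxo-5-[(E)-(5-oxodihydrofuran-2(3H)-ylidene)methyl]-4-{[(triisopropylsilyl)oxy]methyl}cyclohex-4-en-1-yl 2,4-bis[(tert-butyldimethylsilyl)oxy]-6-methylbenzoate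
Conditions: Pd(PPh3)4 (5 mol %), Et3N, n-Bu4NCl, DMF, rt → 40 °C
Reagents that add atoms: none
Why: This is the known palladium-catalysed coupling–cyclization of 4-alkynoic acids with vinyl triflates, in which zerovalent palladium adds oxidatively, the carboxylate attacks the alkyne bound to the vinylpalladium species in an anti 5-exo-dig mode, and reductive elimination forms C4a–C4 and the E ylidene lactone without any protecting group on the acid.

Step 9
Reactants: 14 silylated ylidene lactone
Product: 17 3-[(6R,7R)-6-(2,4-dihydroxy-6-methylbenzoyloxy)-7-methyl-8-oxo-5,6,7,8-tetrahydro-1H-isochromen-3-yl]propanoic acid (target), via desilylated ylidene lactone 15 (not isolated), via spiroketal dienol 16 (not isolated)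
Conditions: HF·pyridine, pyridine, THF, 0 °C → rt; pH 7 phosphate buffer work-up
Reagents that add atoms: none
Why: Proposed new method: fluoride strips the TIPS ether and both aryl TBS ethers to give 15, whose C1 hydroxyl adds to C3, the δ-carbon of the C8=O/C8a=C4a/C4=C3 dienone, to give spiroketal dienol 16, and re-formation of the C8 ketone then expels the lactone carboxylate (vinylogous addition–elimination), so that O2–C3 is made and the propanoic acid is released in the same event. The closest known reaction types are the transvinylation of alcohols with enol esters, the addition–elimination of alcohols on β-acyloxy enones and the acid-induced recyclization of furylmethyl-substituted benzyl alcohols to isochromenes, none of which has been run on a dienone-conjugated ylidene lactone. Ring B closes in the 6-endo-trig mode while the five-membered lactone opens. No lasting stereocenter is created, since the spiro carbon of 16 returns to sp2, and C6 and C7 stay untouched because the weakly acidic pyridinium fluoride buffer does not enolize C8 towards C7. The step needs attack at C3 and not at the lactone carbonyl or at C4: acyl attack would require a nine-membered ring, and C4 is the electron-rich position of the dienone, so the furan-forming 5-exo path open to a corresponding enynol does not exist here. Adventitious water only diverts material to the 4-oxo acid, which reaches the same product by hemiketalization and dehydration.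

Compound list
1 | (R)-(−)-carvone | CC1=CC[C@H](CC1=O)C(C)=C | starting material
2 | (5R,6R)-2-methyl-5-(prop-1-en-2-yl)-6-{[(triisopropylsilyl)oxy]methyl}cyclohex-2-en-1-one | CC1=CC[C@@H](C(C)=C)[C@H](CO[Si](C(C)C)(C(C)C)C(C)C)C1=O | intermediate
3 | (1R,3R,4R,6R)-1-methyl-4-(prop-1-en-2-yl)-3-{[(triisopropylsilyl)oxy]methyl}-7-oxabicyclo[4.1.0]heptan-2-one | C[C@@]12O[C@@H]1C[C@@H](C(C)=C)[C@H](CO[Si](C(C)C)(C(C)C)C(C)C)C2=O | intermediate
4 | (2R,3R,5R,6R)-3-hydroxy-2-methyl-5-(prop-1-en-2-yl)-6-{[(triisopropylsilyl)oxy]methyl}cyclohexan-1-one | C[C@@H]1[C@H](O)C[C@@H](C(C)=C)[C@H](CO[Si](C(C)C)(C(C)C)C(C)C)C1=O | intermediate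
5 | orsellinic acid | Cc1cc(O)cc(O)c1C(=O)O | starting material
6 | tert-butyldimethylsilyl 2,4-bis[(tert-butyldimethylsilyl)oxy]-6-methylbenzoate | Cc1cc(O[Si](C)(C)C(C)(C)C)cc(O[Si](C)(C)C(C)(C)C)c1C(=O)O[Si](C)(C)C(C)(C)C | intermediate
7 | 2,4-bis[(tert-butyldimethylsilyl)oxy]-6-methylbenzoyl chloride (not isolated) | Cc1cc(O[Si](C)(C)C(C)(C)C)cc(O[Si](C)(C)C(C)(C)C)c1C(=O)Cl | intermediate
8 | (1R,2R,4R,5R)-2-methyl-3-oxo-5-(prop-1-en-2-yl)-4-{[(triisopropylsilyl)oxy]methyl}cyclohexyl 2,4-bis[(tert-butyldimethylsilyl)oxy]-6-methylbenzoate | C[C@@H]1[C@H](OC(=O)c2c(C)cc(O[Si](C)(C)C(C)(C)C)cc2O[Si](C)(C)C(C)(C)C)C[C@@H](C(C)=C)[C@H](CO[Si](C(C)C)(C(C)C)C(C)C)C1=O | intermediate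
9 | methoxy hydroperoxide: 8 with the isopropenyl group replaced by 2-hydroperoxy-2-methoxyethan-2-yl (side-chain center undefined, not isolated) | C[C@@H]1[C@H](OC(=O)c2c(C)cc(O[Si](C)(C)C(C)(C)C)cc2O[Si](C)(C)C(C)(C)C)C[C@@H](C(C)(OC)OO)[C@H](CO[Si](C(C)C)(C(C)C)C(C)C)C1=O | intermediate
10 | TEMPO alkoxyamine: 8 with the isopropenyl group replaced by (2,2,6,6-tetramethylpiperidin-1-yl)oxy (epimers at C4a, not isolated) | C[C@@H]1[C@H](OC(=O)c2c(C)cc(O[Si](C)(C)C(C)(C)C)cc2O[Si](C)(C)C(C)(C)C)CC(ON2C(C)(C)CCCC2(C)C)[C@H](CO[Si](C(C)C)(C(C)C)C(C)C)C1=O | intermediate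
11 | (1R,2R)-5-hydroxy-2-methyl-3-oxo-4-{[(triisopropylsilyl)oxy]methyl}cyclohex-4-en-1-yl 2,4-bis[(tert-butyldimethylsilyl)oxy]-6-methylbenzoate | C[C@@H]1[C@H](OC(=O)c2c(C)cc(O[Si](C)(C)C(C)(C)C)cc2O[Si](C)(C)C(C)(C)C)CC(O)=C(CO[Si](C(C)C)(C(C)C)C(C)C)C1=O | intermediate
12 | (1R,2R)-2-methyl-3-oxo-4-{[(triisopropylsilyl)oxy]methyl}-5-[(trifluoromethanesulfonyl)oxy]cyclohex-4-en-1-yl 2,4-bis[(tert-butyldimethylsilyl)oxy]-6-methylbenzoate | C[C@@H]1[C@H](OC(=O)c2c(C)cc(O[Si](C)(C)C(C)(C)C)cc2O[Si](C)(C)C(C)(C)C)CC(OS(=O)(=O)C(F)(F)F)=C(CO[Si](C(C)C)(C(C)C)C(C)C)C1=O | intermediate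
13 | pent-4-ynoic acid | C#CCCC(=O)O | starting material
14 | (1R,2R)-2-methyl-3-oxo-5-[(E)-(5-oxodihydrofuran-2(3H)-ylidene)methyl]-4-{[(triisopropylsilyl)oxy]methyl}cyclohex-4-en-1-yl 2,4-bis[(tert-butyldimethylsilyl)oxy]-6-methylbenzoate | C[C@@H]1[C@H](OC(=O)c2c(C)cc(O[Si](C)(C)C(C)(C)C)cc2O[Si](C)(C)C(C)(C)C)CC(/C=C2/OC(=O)CC2)=C(CO[Si](C(C)C)(C(C)C)C(C)C)C1=O | intermediate
15 | (1R,2R)-4-(hydroxymethyl)-2-methyl-3-oxo-5-[(E)-(5-oxodihydrofuran-2(3H)-ylidene)methyl]cyclohex-4-en-1-yl 2,4-dihydroxy-6-methylbenzoate (not isolated) | C[C@@H]1[C@H](OC(=O)c2c(C)cc(O)cc2O)CC(/C=C2/OC(=O)CC2)=C(CO)C1=O | intermediate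
16 | spiroketal dienol: O2 bonded to C3, C3 spiro to the γ-lactone, double bonds C4=C4a and C8a=C8(OH), (6R,7R), spiro center undefined (not isolated) | C[C@@H]1[C@H](OC(=O)c2c(C)cc(O)cc2O)CC2=CC3(CCC(=O)O3)OCC2=C1O | intermediate
17 | 3-[(6R,7R)-6-(2,4-dihydroxy-6-methylbenzoyloxy)-7-methyl-8-oxo-5,6,7,8-tetrahydro-1H-isochromen-3-yl]propanoic acid | Cc1cc(O)cc(O)c1C(=O)O[C@@H]1CC2=C(COC(CCC(=O)O)=C2)C(=O)[C@@H]1C | target

Total step count: 9. Longest linear sequence: 8 steps from (R)-carvone (steps 1, 2, 3, 5, 6, 7, 8, 9).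

Steps most likely to fail

1. Step 9.
- What may go wrong: the freed alcohol may add too slowly to the weakly activated δ-carbon. The adduct may also ketonize and rest at the spiroketal lactone stage instead of expelling the carboxylate.
- Fallback: it uses known chemistry, sets out from 12 and comes back at 17. Sonogashira coupling of 12 with commercial methyl pent-4-ynoate (PdCl2(PPh3)2, CuI, i-Pr2NEt, THF, 0 °C) gives the silylated enynone methyl ester F1. HF·pyridine gives the enynone triol methyl ester F2. A 6-endo-dig hydroalkoxylation catalysed by (Ph3P)AuNTf2 gives the methyl ester of the target F3. Its regiochemistry is directed to C3 by the polarization of the enynone. Pig liver esterase at pH 7 cleaves only the unhindered methyl ester and gives 17.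

2. Step 6.
- What may go wrong: the peracid may over-oxidize the enolic dione. The dione may also lose silanol or the aroic acid, with aromatization, during the oxidative stage.
- Fallback: it sets out from 10 and comes back at 11. The alkoxyamine 10 is isolated and its N–O bond is cleaved reductively (Zn, AcOH, THF) to the β-hydroxy ketone F4. Anhydrous Dess–Martin oxidation buffered with NaHCO3 gives 11, which goes straight into step 7, so no peracid ever meets the dione.

3. Step 8.
- What may go wrong: the amine may induce β-elimination of the aroyloxy group with aromatization. Carboxylate or chloride in DMF may cleave the aryl silyl ethers. Plain alkynylation without lactonization may also occur.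
- Fallback: it sets out from 12 and comes back at 16. Sonogashira coupling of 12 with 13 at 0 °C (PdCl2(PPh3)2, CuI, i-Pr2NEt, THF) gives the silylated enynoic acid F5. A separate 5-exo-dig cycloisomerization catalysed by AgNO3 in acetone gives the (Z)-ylidene lactone F6. Under the conditions of step 9 this is desilylated to the Z lactone triol F7. Its alkene geometry is lost on addition of the alcohol, so the route is rejoined at 16.

Further compounds
F1 | step 9 | (1R,2R)-5-(5-methoxy-5-oxopent-1-yn-1-yl)-2-methyl-3-oxo-4-{[(triisopropylsilyl)oxy]methyl}cyclohex-4-en-1-yl 2,4-bis[(tert-butyldimethylsilyl)oxy]-6-methylbenzoate | C[C@@H]1[C@H](OC(=O)c2c(C)cc(O[Si](C)(C)C(C)(C)C)cc2O[Si](C)(C)C(C)(C)C)CC(C#CCCC(=O)OC)=C(CO[Si](C(C)C)(C(C)C)C(C)C)C1=O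
F2 | step 9 | (1R,2R)-4-(hydroxymethyl)-5-(5-methoxy-5-oxopent-1-yn-1-yl)-2-methyl-3-oxocyclohex-4-en-1-yl 2,4-dihydroxy-6-methylbenzoate | C[C@@H]1[C@H](OC(=O)c2c(C)cc(O)cc2O)CC(C#CCCC(=O)OC)=C(CO)C1=O
F3 | step 9 | methyl 3-[(6R,7R)-6-(2,4-dihydroxy-6-methylbenzoyloxy)-7-methyl-8-oxo-5,6,7,8-tetrahydro-1H-isochromen-3-yl]propanoate | Cc1cc(O)cc(O)c1C(=O)O[C@@H]1CC2=C(COC(CCC(=O)OC)=C2)C(=O)[C@@H]1C
F4 | step 6 | (1R,2R,4S)-5-hydroxy-2-methyl-3-oxo-4-{[(triisopropylsilyl)oxy]methyl}cyclohexyl 2,4-bis[(tert-butyldimethylsilyl)oxy]-6-methylbenzoate (epimers at the carbinol carbon) | C[C@@H]1[C@H](OC(=O)c2c(C)cc(O[Si](C)(C)C(C)(C)C)cc2O[Si](C)(C)C(C)(C)C)CC(O)[C@H](CO[Si](C(C)C)(C(C)C)C(C)C)C1=O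
F5 | step 8 | 5-[(4R,5R)-5-{2,4-bis[(tert-butyldimethylsilyl)oxy]-6-methylbenzoyloxy}-4-methyl-3-oxo-2-{[(triisopropylsilyl)oxy]methyl}cyclohex-1-en-1-yl]pent-4-ynoic acid | C[C@@H]1[C@H](OC(=O)c2c(C)cc(O[Si](C)(C)C(C)(C)C)cc2O[Si](C)(C)C(C)(C)C)CC(C#CCCC(=O)O)=C(CO[Si](C(C)C)(C(C)C)C(C)C)C1=O
F6 | step 8 | Z isomer of 14 | C[C@@H]1[C@H](OC(=O)c2c(C)cc(O[Si](C)(C)C(C)(C)C)cc2O[Si](C)(C)C(C)(C)C)CC(/C=C2\OC(=O)CC2)=C(CO[Si](C(C)C)(C(C)C)C(C)C)C1=O
F7 | step 8 | Z isomer of 15 | C[C@@H]1[C@H](OC(=O)c2c(C)cc(O)cc2O)CC(/C=C2\OC(=O)CC2)=C(CO)C1=O
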